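**Retrosynthetic overview**
1. Oxonene last: C6–C7 by intramolecular CrCl2/NiCl2 coupling of a (Z)-vinyl iodide with a C6 aldehyde, which also sets C6.
2. Oxepane before that: C16–O–C3 by primary triflate displacement, after hydroboration of a C14 isopropenyl group (sets C15).
3. Tetrahydrofuran: C9–C10 and C9–O in one oxocarbenium/enol carbamate annulation that also unveils the C11 ketone (sets C9, C10).
4. Key C1–C2 bond: a titanated 1-(carbamoyloxy)allyl unit, i.e. the β-carbanion (homoenolate) equivalent of the C11 ketone, adds to an α-alkoxy aldehyde (sets C1, C2).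
5. Fragments: enol carbamate A from (+)-α-pinene (cyclohexane preformed; C12 and C14 from the pinane), aldehyde B from nerol (C3), iodoenal C from but-2-yn-1-ol. Ring order: cyclohexene, tetrahydrofuran, oxepane, oxonene.

Assumption: labels C1–C16 follow asbestinin numbering (cyclohexane C1, C10–C14; C2–O–C9 tetrahydrofuran; C3–O–C16 oxepane; OAc on C11, OH on C6), and the SMILES fixes the configuration as 1S,2S,3S,6R,9S,10R,11R,12R,14S,15R, which requires the (+)-pinene series.

**Step 1**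
Reactants: 1 (1R,5R)-(+)-α-pinene
Product: 4 (1R,5R)-(+)-β-pinene, via pinenylpotassium 2 (not isolated), via dimethyl myrtenylboronate 3 (not isolated)
Conditions: n-BuLi, KOt-Bu, hexane, 25 °C; B(OMe)3, −78 °C; aq HCl, 25 °C
Reagents that add atoms: none
Why: Allylic potassiation of the C10 methyl, borylation and SE2′ protonolysis of the allylboronate move the double bond to the exocyclic position against thermodynamics (known α- to β-pinene isomerisation); no stereocentre is touched.

**Step 2**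
Reactants: 4 (1R,5R)-(+)-β-pinene
Product: 6 (1S,5R)-(−)-nopinone, via ozonide 5 (not isolated)
Conditions: O3, CH2Cl2, −78 °C; Me2S, −78 to 25 °C
Reagents that add atoms: ozone, [O-][O+]=O
Why: Ozonolysis of the 1,1-disubstituted alkene with reductive work-up gives the ketone; both bridgehead centres are retained.

**Step 3**
Reactants: 6 (1S,5R)-(−)-nopinone
Product: 8 (1S,3R,5R)-3,6,6-trimethylbicyclo[3.1.1]heptan-2-one, via lithium enolate 7 (not isolated)
Conditions: LiN(iPr)2, THF, −78 °C; MeI, −78 to 0 °C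
Reagents that add atoms: iodomethane, CI
Why: Kinetic enolate alkylation; MeI attacks anti to the gem-dimethyl bridge of the rigid bicycle, which fixes the future C12 methyl.

**Step 4**
Reactants: 8 (1S,3R,5R)-3,6,6-trimethylbicyclo[3.1.1]heptan-2-one
Product: 9 (4S,6R)-6-methyl-4-(prop-1-en-2-yl)cyclohex-1-en-1-yl acetate
Conditions: Ac2O, Zn(OAc)2 (0.2 equiv), BF3·OEt2 (0.2 equiv), 0 to 25 °C
Reagents that add atoms: acetic anhydride, CC(=O)OC(C)=O
Why: Lewis-acid-promoted cyclobutane fragmentation with enol acetylation (heterolysis of the bond between the α-bridgehead and CMe2, then proton loss to the isopropenyl group); C14 and C12 come unchanged from the pinane and end up trans, and the enol double bond is fixed toward C10.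

**Step 5**
Reactants: 9 (4S,6R)-6-methyl-4-(prop-1-en-2-yl)cyclohex-1-en-1-yl acetate
Product: 11 (4S,6R)-6-methyl-4-(prop-1-en-2-yl)cyclohex-1-en-1-yl N,N-diisopropylcarbamate, via lithium enolate 10 (not isolated)
Conditions: MeLi (2.1 equiv), THF, 0 °C; ClC(O)N(iPr)2, DMPU, −78 to 25 °C
Reagents that add atoms: N,N-diisopropylcarbamoyl chloride, CC(C)N(C(C)C)C(Cl)=O
Why: MeLi cleavage of the enol acetate gives the regiodefined lithium enolate without touching the C12 centre, and O-carbamoylation gives the 1-alkenyl carbamate.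

**Step 6**
Reactants: 12 nerol
Product: 13 [(2S,3R)-3-methyl-3-(4-methylpent-3-en-1-yl)oxiran-2-yl]methanol
Conditions: Ti(OiPr)4 (5 mol %), L-(+)-diethyl tartrate (6 mol %), t-BuOOH, 4 Å sieves, CH2Cl2, −20 °C
Reagents that add atoms: tert-butyl hydroperoxide, CC(C)(C)OO
Why: Sharpless asymmetric epoxidation of the (Z)-allylic alcohol; the L-tartrate catalyst delivers oxygen to one face to give the (2S,3R)-epoxide.

**Step 7**
Reactants: 13 [(2S,3R)-3-methyl-3-(4-methylpent-3-en-1-yl)oxiran-2-yl]methanol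
Product: 14 (2S,3S)-3,7-dimethyl-3-(naphthalen-2-ylmethoxy)oct-6-ene-1,2-diol
Conditions: naphthalen-2-ylmethanol (5 equiv), BF3·OEt2 (5 mol %), CH2Cl2, −40 °C
Reagents that add atoms: naphthalen-2-ylmethanol, OCc1ccc2ccccc2c1
Why: Acid-catalysed epoxide alcoholysis at the tertiary carbon with inversion installs the protected C3 ether in the S configuration.

**Step 8**
Reactants: 14 (2S,3S)-3,7-dimethyl-3-(naphthalen-2-ylmethoxy)oct-6-ene-1,2-diol
Product: 15 (2S)-2,6-dimethyl-2-(naphthalen-2-ylmethoxy)hept-5-enal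
Conditions: NaIO4, THF/H2O, 0 °C
Reagents that add atoms: none
Why: Glycol cleavage gives the α-alkoxy aldehyde; the quaternary centre cannot epimerise.

**Step 9**
Reactants: 16 but-2-yn-1-ol
Product: 18 (2Z)-3-iodobut-2-en-1-ol, via vinylalanate 17 (not isolated)
Conditions: NaAlH2(OCH2CH2OMe)2, THF, 0 °C; I2, −78 °C
Reagents that add atoms: iodine, II
Why: Alkoxide-directed trans-hydroalumination places aluminium on C3, and iodinolysis with retention gives the Z-iodoalkene.

**Step 10**
Reactants: 18 (2Z)-3-iodobut-2-en-1-ol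
Product: 19 (2Z)-3-iodobut-2-enal
Conditions: MnO2, CH2Cl2, 25 °C
Reagents that add atoms: none
Why: Neutral allylic oxidation with MnO2 keeps the Z geometry.

**Step 11**
Reactants: 11 (4S,6R)-6-methyl-4-(prop-1-en-2-yl)cyclohex-1-en-1-yl N,N-diisopropylcarbamate, 15 (2S)-2,6-dimethyl-2-(naphthalen-2-ylmethoxy)hept-5-enal
Product: 22 (3S,4R,6R)-3-[(1S,2S)-1-hydroxy-2,6-dimethyl-2-(naphthalen-2-ylmethoxy)hept-5-en-1-yl]-6-methyl-4-(prop-1-en-2-yl)cyclohex-1-en-1-yl N,N-diisopropylcarbamate, via allyllithium 20 (not isolated), via allyltitanium 21 (not isolated)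
Conditions: s-BuLi, TMEDA, Et2O, −78 °C; ClTi(OiPr)3, −78 °C; 15, −78 °C; aq NH4Cl
Reagents that add atoms: none
Why: Hoppe homoaldol reaction of a ketone homoenolate equivalent: carbamate-directed γ-deprotonation removes the pseudoaxial C1–H cis to the isopropenyl group, lithium–titanium exchange inverts, and the aldehyde is delivered to C1 on the titanium face (anti to C14) through a cyclic six-membered transition state with its quaternary residue turned away from the carbocycle, which sets C1 and C2 (H1/H2 anti, as the 2,9-bridged core needs) and regenerates the enol carbamate at C10=C11.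

**Step 12**
Reactants: 22 homoaldol adduct (enol carbamate alcohol), 19 (2Z)-3-iodobut-2-enal
Product: 24 bicyclic C11 ketone (cis-fused 2,9-epoxy core; C9 (Z)-2-iodoprop-1-enyl; C14 isopropenyl), via oxocarbenium ion 23 (not isolated)
Conditions: BF3·OEt2, CH2Cl2, −78 to −40 °C; aq NaHCO3
Reagents that add atoms: none
Why: Mukaiyama–Prins-type annulation: the hemiacetal from the C2 hydroxyl and the enal ionises to an E-oxocarbenium ion that the enol carbamate attacks from the tethered face, giving the cis ring fusion at C10 and placing the C9 alkenyl group pseudoequatorial (cis to the C2 side chain across oxygen), while loss of the carbamoyl group to fluoride reveals the C11 ketone.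

**Step 13**
Reactants: 24 bicyclic C11 ketone
Product: 26 C11 acetate (11R), via aluminium alkoxide 25 (not isolated)
Conditions: iBu2AlH, CH2Cl2, −78 °C; then pyridine, DMAP, Ac2O, −78 to 0 °C
Reagents that add atoms: acetic anhydride, CC(=O)OC(C)=O
Why: One-pot reductive acetylation; hydride attacks the convex face, anti to the axial C12 methyl and the C10–C9 bond, giving the 11R alkoxide that is acetylated in situ before the ketone can epimerise at C12.

**Step 14**
Reactants: 26 C11 acetate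
Product: 28 C16 primary alcohol (15R), via alkylborane 27 (not isolated)
Conditions: 9-BBN, THF, 0 to 25 °C; H2O2, aq NaOAc, 0 °C
Reagents that add atoms: hydrogen peroxide, OO
Why: Hydroboration–oxidation; 9-BBN takes only the 1,1-disubstituted alkene (not the trisubstituted alkene or the iodoalkene) and adds from the C13 side of the A(1,3)-minimised isopropenyl rotamer, which gives 15R.

**Step 15**
Reactants: 28 C16 primary alcohol
Product: 29 C3/C16 diol
Conditions: DDQ, CH2Cl2/pH 7 buffer, 0 °C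
Reagents that add atoms: none
Why: Oxidative cleavage of the naphthylmethyl ether frees the tertiary C3 hydroxyl without touching the acetate, the alkenes or the vinyl iodide.

**Step 16**
Reactants: 29 C3/C16 diol
Product: 31 oxepane tetracycle (prenyl-type alkene and vinyl iodide intact), via primary triflate 30 (not isolated)
Conditions: Tf2O, 2,6-lutidine, CH2Cl2, −78 to 0 °C
Reagents that add atoms: none
Why: Selective triflation of the primary alcohol followed by intramolecular Williamson-type displacement by the tertiary C3 hydroxyl closes the oxepane; no stereocentre is involved.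

**Step 17**
Reactants: 31 oxepane tetracycle
Product: 33 C6 aldehyde, via ozonide 32 (not isolated)
Conditions: O3 (1.0 equiv), CH2Cl2, −78 °C; PPh3
Reagents that add atoms: ozone, [O-][O+]=O
Why: Ozonolysis is selective for the electron-rich trisubstituted alkene over the electron-poor iodoalkene and reveals the C6 aldehyde.

**Step 18**
Reactants: 33 C6 aldehyde
Product: 35 target, via alkenylchromium 34 (not isolated)
Conditions: CrCl2, NiCl2 (cat.), DMSO, 25 °C, 3 mM
Reagents that add atoms: none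
Why: Nozaki–Hiyama–Kishi macrocyclisation; the alkenylchromium forms and adds with retention of the Z geometry, closing the nine-membered ring, and the bridged transition state with the aldehyde oxygen turned outward is expected to give the 6R alcohol.

**Compound list**
1 | (1R,5R)-(+)-α-pinene | CC1=CC[C@@H]2C[C@H]1C2(C)C | starting material
2 | pinenylpotassium (α-pinene potassiated at C10) | [K]CC1=CC[C@@H]2C[C@H]1C2(C)C | intermediate
3 | dimethyl myrtenylboronate | COB(OC)CC1=CC[C@@H]2C[C@H]1C2(C)C | intermediate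
4 | (1R,5R)-(+)-β-pinene | C=C1CC[C@@H]2C[C@H]1C2(C)C | intermediate
5 | β-pinene ozonide (spiro-1,2,4-trioxolane, spiro centre unassigned) | C1OOC2(O1)CC[C@@H]3C[C@H]2C3(C)C | intermediate
6 | (1S,5R)-(−)-nopinone | O=C1CC[C@@H]2C[C@H]1C2(C)C | intermediate
7 | lithium enolate of 6 | [Li]OC1=CC[C@@H]2C[C@H]1C2(C)C | intermediate
8 | (1S,3R,5R)-3,6,6-trimethylbicyclo[3.1.1]heptan-2-one | O=C1[C@H](C)C[C@@H]2C[C@H]1C2(C)C | intermediate
9 | (4S,6R)-6-methyl-4-(prop-1-en-2-yl)cyclohex-1-en-1-yl acetate | CC(=O)OC1=CC[C@@H](C[C@H]1C)C(C)=C | intermediate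
10 | lithium (4S,6R)-6-methyl-4-(prop-1-en-2-yl)cyclohex-1-en-1-olate | [Li]OC1=CC[C@@H](C[C@H]1C)C(C)=C | intermediate
11 | (4S,6R)-6-methyl-4-(prop-1-en-2-yl)cyclohex-1-en-1-yl N,N-diisopropylcarbamate (fragment A) | CC(C)N(C(C)C)C(=O)OC1=CC[C@@H](C[C@H]1C)C(C)=C | intermediate
12 | nerol, (2Z)-3,7-dimethylocta-2,6-dien-1-ol | CC(C)=CCC/C(C)=C\CO | starting material
13 | [(2S,3R)-3-methyl-3-(4-methylpent-3-en-1-yl)oxiran-2-yl]methanol | OC[C@@H]1O[C@]1(C)CCC=C(C)C | intermediate
14 | (2S,3S)-3,7-dimethyl-3-(naphthalen-2-ylmethoxy)oct-6-ene-1,2-diol | OC[C@H](O)[C@@](C)(OCc1ccc2ccccc2c1)CCC=C(C)C | intermediate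
15 | (2S)-2,6-dimethyl-2-(naphthalen-2-ylmethoxy)hept-5-enal (fragment B) | O=C[C@@](C)(OCc1ccc2ccccc2c1)CCC=C(C)C | intermediate
16 | but-2-yn-1-ol | CC#CCO | starting material
17 | sodium vinylalanate (five-membered oxa-alumina cycle, Al on C3) | [Na+].CC1=CCO[Al-]1(OCCOC)OCCOC | intermediate
18 | (2Z)-3-iodobut-2-en-1-ol | C/C(I)=C/CO | intermediate
19 | (2Z)-3-iodobut-2-enal (fragment C) | C/C(I)=C/C=O | intermediate
20 | α-lithiated allyl carbamate (Li on C11, face cis to isopropenyl; TMEDA complex) | [Li][C@]1(OC(=O)N(C(C)C)C(C)C)C=C[C@@H](C[C@H]1C)C(C)=C | intermediate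
21 | allyltitanium triisopropoxide (Ti on C11, face anti to isopropenyl) | CC(C)O[Ti](OC(C)C)(OC(C)C)[C@@]1(OC(=O)N(C(C)C)C(C)C)C=C[C@@H](C[C@H]1C)C(C)=C | intermediate
22 | (3S,4R,6R)-3-[(1S,2S)-1-hydroxy-2,6-dimethyl-2-(naphthalen-2-ylmethoxy)hept-5-en-1-yl]-6-methyl-4-(prop-1-en-2-yl)cyclohex-1-en-1-yl N,N-diisopropylcarbamate | CC(C)N(C(C)C)C(=O)OC1=C[C@@H]([C@H](O)[C@@](C)(OCc2ccc3ccccc3c2)CCC=C(C)C)[C@@H](C[C@H]1C)C(C)=C | intermediate
23 | oxocarbenium ion from 22 and 19 (C2–O+=C9) | CC(C)N(C(C)C)C(=O)OC1=C[C@@H]([C@H]([O+]=C/C=C(/C)I)[C@@](C)(OCc2ccc3ccccc3c2)CCC=C(C)C)[C@@H](C[C@H]1C)C(C)=C | intermediate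
24 | cis-fused hexahydro-2-benzofuran-4(1H)-one: C11 ketone, C2–O–C9 ether, C9 (Z)-2-iodoprop-1-enyl, C2 side chain C3(Me)(O-naphthylmethyl)CH2CH2CH=CMe2, C12 methyl, C14 isopropenyl; C1, C2, C3, C9, C10, C12, C14 as in 35 | O=C1[C@@H]([C@H](/C=C(/C)I)O[C@@H]3[C@@](C)(OCc4ccc5ccccc5c4)CCC=C(C)C)[C@@H]3[C@@H](C[C@H]1C)C(C)=C | intermediate
25 | diisobutylaluminium 11R-alkoxide of reduced 24 | CC(C)C[Al](CC(C)C)O[C@H]1[C@@H]([C@H](/C=C(/C)I)O[C@@H]3[C@@](C)(OCc4ccc5ccccc5c4)CCC=C(C)C)[C@@H]3[C@@H](C[C@H]1C)C(C)=C | intermediate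
26 | 11R acetate of reduced 24 (all other centres as in 24) | CC(=O)O[C@H]1[C@@H]([C@H](/C=C(/C)I)O[C@@H]3[C@@](C)(OCc4ccc5ccccc5c4)CCC=C(C)C)[C@@H]3[C@@H](C[C@H]1C)C(C)=C | intermediate
27 | B-alkyl-9-BBN adduct at C16 (15S) | CC(=O)O[C@H]1[C@@H]([C@H](/C=C(/C)I)O[C@@H]3[C@@](C)(OCc4ccc5ccccc5c4)CCC=C(C)C)[C@@H]3[C@@H](C[C@H]1C)[C@@H](C)CB6C7CCCC6CCC7 | intermediate
28 | C16 primary alcohol (15R), C3 naphthylmethyl ether | CC(=O)O[C@H]1[C@@H]([C@H](/C=C(/C)I)O[C@@H]3[C@@](C)(OCc4ccc5ccccc5c4)CCC=C(C)C)[C@@H]3[C@@H](C[C@H]1C)[C@@H](C)CO | intermediate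
29 | C3 tertiary / C16 primary diol | CC(=O)O[C@H]1[C@@H]([C@H](/C=C(/C)I)O[C@@H]3[C@@](C)(O)CCC=C(C)C)[C@@H]3[C@@H](C[C@H]1C)[C@@H](C)CO | intermediate
30 | C16 primary triflate of 29 | CC(=O)O[C@H]1[C@@H]([C@H](/C=C(/C)I)O[C@@H]3[C@@](C)(O)CCC=C(C)C)[C@@H]3[C@@H](C[C@H]1C)[C@@H](C)COS(=O)(=O)C(F)(F)F | intermediate
31 | oxepane tetracycle: C3–O–C16 closed, C3 bearing CH2CH2CH=CMe2, C9 bearing (Z)-2-iodoprop-1-enyl | CC(=O)O[C@H]1[C@@H]([C@H](/C=C(/C)I)O[C@@H]34)[C@@H]3[C@@H](C[C@H]1C)[C@@H](C)CO[C@@]4(C)CCC=C(C)C | intermediate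
32 | ozonide of 31 (1,2,4-trioxolane, C6 unassigned) | CC(=O)O[C@H]1[C@@H]([C@H](/C=C(/C)I)O[C@@H]34)[C@@H]3[C@@H](C[C@H]1C)[C@@H](C)CO[C@@]4(C)CCC5OC(C)(C)OO5 | intermediate
33 | C6 aldehyde with C7 (Z)-vinyl iodide | CC(=O)O[C@H]1[C@@H]([C@H](/C=C(/C)I)O[C@@H]34)[C@@H]3[C@@H](C[C@H]1C)[C@@H](C)CO[C@@]4(C)CCC=O | intermediate
34 | C7 alkenylchromium dichloride (trivalent chromium) | CC(=O)O[C@H]1[C@@H]([C@H](/C=C(/C)[Cr](Cl)Cl)O[C@@H]34)[C@@H]3[C@@H](C[C@H]1C)[C@@H](C)CO[C@@]4(C)CCC=O | intermediate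
35 | target (1S,2S,3S,6R,9S,10R,11R,12R,14S,15R; 7Z) | CC(=O)O[C@H]1[C@@H]2[C@@H]3[C@@H](C[C@H]1C)[C@@H](C)CO[C@@]1(C)CC[C@@H](O)/C(C)=C\[C@@H]2O[C@@H]31 | target

**Count and risk**
Total steps: 18 (fragment A 5, fragment B 3, fragment C 2, union and endgame 8).
Longest linear sequence: 13 steps (steps 1–5 and 11–18, from (+)-α-pinene).

Three steps most likely to fail:

Step 11 (site and face of lithiation of the hindered enol carbamate; sense at C2). The C2 sense is argued by analogy to cyclohexenyl carbamate homoaldol additions used for related 2,9-bridged cores, and a simple closed chair would give the C2 epimer, so it must be confirmed on 24 by NOE. The fallback addresses the lithiation, not the C2 sense. It sets out from 9 and generates the same organolithium by α-deprotonation of an allylic carbamate instead of γ-deprotonation. MeLi then TMSCl gives the trimethylsilyl enol ether F1; Pd(OAc)2 in MeCN (Saegusa oxidation) gives the enone F2; NaBH4/CeCl3, with hydride anti to the pseudoaxial methyl, gives the allylic alcohol F3; NaH and ClC(O)N(iPr)2 give the allyl carbamate F4. Its single carbinol proton is removed by s-BuLi/TMEDA with retention, and the route is rejoined at 20.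

Step 12 (Z to E drift of the β-iodo oxocarbenium ion, or C12 epimerisation under BF3). The fallback sets out from 22 and installs the iodide after the annulation. Annulation with commercial but-2-ynal diethyl acetal and BF3·OEt2, through a propargylic oxocarbenium ion with no geometry to lose, gives the alkynyl ketone F5. Trans-hydrosilylation with Et3SiH and [Cp*Ru(MeCN)3]PF6 (silicon distal to the propargylic oxygen) gives the (Z)-vinylsilane F6. Iododesilylation with N-iodosuccinimide in hexafluoroisopropanol, with retention, rejoins the route at 24.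

Step 18 (ring closure under substrate control may favour the 6S alcohol). The fallback sets out from 33 and fixes C6 by reagent control. If the chromium-mediated closure gives the 6-epi alcohol F7, Dess–Martin oxidation gives the macrocyclic enone F8. Reduction with (S)-2-methyl-CBS-oxazaborolidine and catecholborane at −78 °C, with the alkenyl group as the large substituent, gives the 6R alcohol and rejoins the route at 35.

**Further compounds**
F1 | step 11 | trimethyl{[(4S,6R)-6-methyl-4-(prop-1-en-2-yl)cyclohex-1-en-1-yl]oxy}silane | C[Si](C)(C)OC1=CC[C@@H](C[C@H]1C)C(C)=C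
F2 | step 11 | (4R,6R)-6-methyl-4-(prop-1-en-2-yl)cyclohex-2-en-1-one | O=C1C=C[C@@H](C[C@H]1C)C(C)=C
F3 | step 11 | (1R,4R,6R)-6-methyl-4-(prop-1-en-2-yl)cyclohex-2-en-1-ol | O[C@H]1C=C[C@@H](C[C@H]1C)C(C)=C
F4 | step 11 | (1R,4R,6R)-6-methyl-4-(prop-1-en-2-yl)cyclohex-2-en-1-yl N,N-diisopropylcarbamate | CC(C)N(C(C)C)C(=O)O[C@H]1C=C[C@@H](C[C@H]1C)C(C)=C
F5 | step 12 | C9 prop-1-ynyl analogue of 24 | O=C1[C@@H]([C@H](C#CC)O[C@@H]3[C@@](C)(OCc4ccc5ccccc5c4)CCC=C(C)C)[C@@H]3[C@@H](C[C@H]1C)C(C)=C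
F6 | step 12 | C9 (Z)-2-(triethylsilyl)prop-1-enyl analogue of 24 | O=C1[C@@H]([C@H](/C=C(/C)[Si](CC)(CC)CC)O[C@@H]3[C@@](C)(OCc4ccc5ccccc5c4)CCC=C(C)C)[C@@H]3[C@@H](C[C@H]1C)C(C)=C
F7 | step 18 | 6-epi-35 (6S alcohol) | CC(=O)O[C@H]1[C@@H]2[C@@H]3[C@@H](C[C@H]1C)[C@@H](C)CO[C@@]1(C)CC[C@H](O)/C(C)=C\[C@@H]2O[C@@H]31
F8 | step 18 | C6 ketone (macrocyclic (Z)-enone) | CC(=O)O[C@H]1[C@@H]2[C@@H]3[C@@H](C[C@H]1C)[C@@H](C)CO[C@@]1(C)CCC(=O)/C(C)=C\[C@@H]2O[C@@H]31
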